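**Assumptions (one line each)**
- Presumed biosynthesis: ent-kauranoid → 7,20-hemiketal (7,20-epoxy) → oxidative C6–C7 scission to the 7,20-lactone 6-aldehyde → reduction; atom labels C1–C20 below are the ent-kaurane positions of the target.
- Centres marked "epimers" (C6 carbinol, C8, C12–S) are carried as mixtures because they are destroyed or reset later; their SMILES leave them open.
- Reagents that occur only in the fallbacks are taken as on hand.

**Retrosynthetic overview**
1. 25 ⇐ kinetic protonation at C16 ⇐ ring D by aldol (C16→C13) ⇐ ring C by Diels–Alder across C8=C9 of spirolactone 15.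
2. The spiro δ-lactone ⇐ C6–C7 glycol scission of the 7,20-hemiketal 11 (carbocyclic ring B), as in the plant.
3. Ring B ⇐ C8 enolate addition to the 7,20-lactone carbonyl of 10; C10 quaternary centre ⇐ Michael addition to pent-1-en-3-one; C5 ⇐ enantioselective Mukaiyama–Michael addition to dienone 2.
4. Ring order: A (bought) → 7,20-lactone → ring B/hemiketal → scission to the spirolactone → ring C → ring D.

**Route**

Step 1
Reactants: 1 4,4-dimethylcyclohex-2-en-1-one
Product: 2 4,4-dimethylcyclohexa-2,5-dien-1-one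
Conditions: DDQ (1.3 equiv), dioxane, reflux
Reagents that add atoms: none
Why: DDQ dehydrogenation (hydride abstraction from the dienol) introduces the second ring double bond and makes the two β-carbons homotopic; no stereocentre is formed.

Step 2
Reactants: 2 4,4-dimethylcyclohexa-2,5-dien-1-one; 3 1,1,2-tris(trimethylsilyloxy)ethene
Product: 5 α-hydroxy acid (C5 set; CH2OH at C10 trans to the side chain; carbinol epimers), via Michael silyl dienol ether 4 (not isolated)
Conditions: o-tolyl-diphenylprolinol oxazaborolidine·HNTf2 (20 mol%), Ph3PO (0.3 equiv), PhMe, −40 °C; then 37% aq. HCHO, Yb(OTf)3 (10 mol%), THF, 0 °C to rt; used crude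
Reagents that add atoms: formaldehyde, C=O
Why: Proposed new method: the triflimide-activated oxazaborolidine binds the dienone carbonyl next to one of its two homotopic vinyl groups, so ketene acetal 3 adds to one β-carbon from the unshielded face and sets C5 (the catalyst antipode is chosen to give the drawn configuration); the closest known reaction is the oxazaborolidinium-catalysed Mukaiyama–Michael addition of silyl ketene acetals to cyclic enones, and the silyl dienol ether 4 is then hydroxymethylated at C10 by the known lanthanide-triflate aqueous formaldehyde aldol.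

Step 3
Reactants: 5 α-hydroxy acid; 6 pent-1-en-3-one
Product: 10 7,20-lactone (C10 quaternary; C20 cis and 3-oxopentyl chain trans to C6; C6 epimers), via tetrakis-silyl dienol ether 7 (not isolated), via silyl enol ether adduct 8 (not isolated), via seco acid 9 (not isolated)
Conditions: Me3SiOTf (4.4 equiv), Et3N (6 equiv), CH2Cl2, 0 °C; pentane, filter; 6 (1.5 equiv), HNTf2 (5 mol%), CH2Cl2, −78 °C; 1 M HCl, THF, rt; TsOH (5 mol%), PhMe, 80 °C
Reagents that add atoms: none
Why: Mukaiyama–Michael addition of the tetrasubstituted silyl enol ether creates the C10 quaternary centre with the new chain anti to the C5 side chain, which leaves C20 cis to C6 so that acid closes the cis-fused 7,20-δ-lactone.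

Step 4
Reactants: 10 7,20-lactone
Product: 11 7,20-hemiketal with ring B closed (6,7-dihydroxy-7,20-epoxy tricycle; 8-propanoyl; C6 and C8 epimers)
Conditions: KOtBu (2.5 equiv), THF, −40 to 0 °C; then AcOH
Reagents that add atoms: none
Why: Intramolecular Claisen-type (Dieckmann-like) addition of the C8 ketone enolate to the lactone carbonyl C7 is the only six-membered closure available and gives carbocyclic ring B as the bridged 7,20-hemiketal of a 7,20-epoxy-ent-kauranoid, whose C7 configuration is fixed by the bicycle.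

Step 5
Reactants: 11 7,20-hemiketal
Product: 12 6,7-seco aldehyde β-keto spirolactone (C5–CHO cis to C20; C8 epimers)
Conditions: Pb(OAc)4 (1.1 equiv), CH2Cl2, 0 °C
Reagents that add atoms: none
Why: Criegee glycol cleavage of the 6,7-diol (hemiketal OH and C6–OH) cuts C6–C7, leaving C7 as the 7,20-lactone carbonyl and C6 as the aldehyde, the laboratory counterpart of the biosynthetic ring B scission; C5, C10 are untouched under these neutral conditions.

Step 6
Reactants: 12 6,7-seco aldehyde β-keto spirolactone
Product: 15 alkylidene β-keto spirolactone (C8=C9), via selenide 13 (not isolated), via selenoxide 14 (not isolated)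
Conditions: PhSeCl, pyridine, CH2Cl2, 0 °C; then NaIO4, NaHCO3, THF–H2O, rt
Reagents that add atoms: none
Why: α-Selenenylation of the β-keto lactone at C8 and selenoxide syn-elimination (Reich–Sharpless dehydrogenation) can only take a C9 hydrogen and gives the doubly activated C8=C9 dienophile.

Step 7
Reactants: 16 1-(phenylsulfanyl)propan-2-one
Product: 17 3-(phenylsulfanyl)but-3-en-2-one
Conditions: (CH2O)n, PhNH2Me+ CF3CO2− (1 equiv), THF, reflux
Reagents that add atoms: paraformaldehyde (formaldehyde), C=O
Why: Mannich-type α-methylenation occurs at the more acidic sulfur-bearing α-carbon and loss of the amine gives the 2-thio enone.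

Step 8
Reactants: 17 3-(phenylsulfanyl)but-3-en-2-one
Product: 18 2-(phenylsulfanyl)-3-(trimethylsilyloxy)buta-1,3-diene
Conditions: Me3SiOTf, Et3N, Et2O, 0 °C
Reagents that add atoms: trimethylsilyl trifluoromethanesulfonate, C[Si](C)(C)OS(=O)(=O)C(F)(F)F
Why: Soft enolisation and O-silylation of the methyl ketone (its only enolisable site) gives the 2-silyloxy-3-arylthio diene.

Step 9
Reactants: 15 alkylidene β-keto spirolactone; 18 2-(phenylsulfanyl)-3-(trimethylsilyloxy)buta-1,3-diene
Product: 19 Diels–Alder adduct (ring C cyclohexene with C12–SPh and C13–OSiMe3; C8 and C9 as in 25)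
Conditions: 18 (2.5 equiv), BHT (cat.), PhMe, 60 °C
Reagents that add atoms: none
Why: Thermal Diels–Alder reaction in which sulfur controls regiochemistry ("para" to the acyl-bearing carbon), so C11 bonds to C9 and C14 to C8 and the oxygen lands on C13; suprafacial addition to the face of C8=C9 anti to the bulky C5 branch (on the side of the flat C1 carbonyl) sets the C9–H and C8 quaternary centres cis to each other.

Step 10
Reactants: 19 Diels–Alder adduct
Product: 21 13,15-diketone 6-aldehyde, via phenylsulfanyl ketone 20 (not isolated)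
Conditions: Zn dust, AcOH–THF–H2O (3:3:1), rt
Reagents that add atoms: none
Why: Aqueous acid hydrolyses the silyl enol ether to the C13 ketone and zinc then removes the α-phenylsulfanyl group (dissolving-metal reductive cleavage of an α-heteroatom ketone).

Step 11
Reactants: 21 13,15-diketone 6-aldehyde
Product: 22 13,15-diketone 6-alcohol
Conditions: NaBH(OAc)3 (1.5 equiv), AcOH (1 equiv), ClCH2CH2Cl, rt
Reagents that add atoms: none
Why: Triacetoxyborohydride reduces the aldehyde chemoselectively and leaves the three ketones and the lactone; the reduction is placed after step 9 because a free C6–OH would add to the C8=C9 acceptor.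

Step 12
Reactants: 22 13,15-diketone 6-alcohol
Product: 23 ring D ketol (13-hydroxy-16-methyl-15-ketone; C16 epimers)
Conditions: KOtBu (0.2 equiv), t-BuOH–THF, 0 °C
Reagents that add atoms: none
Why: Intramolecular aldol addition of the C16 enolate to the C13 ketone closes the bicyclo[3.2.1]octane; the bridge can only form on the face of ring C that carries the C8 acyl group, which fixes C13.

Step 13
Reactants: 23 ring D ketol (C16 epimers)
Product: 25 target, via trilithium enolate 24 (not isolated)
Conditions: LiN(iPr)2 (4 equiv), THF, −78 °C; then AcOH in THF, −78 °C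
Reagents that add atoms: none
Why: Kinetic protonation of the C15–C16 enolate (the only enolisable site) from the open exo face, on the side of the one-carbon C14 bridge, puts H exo and the methyl endo, giving the less stable (16R) epimer from either C16 epimer.

**Compound list**

1 | 4,4-dimethylcyclohex-2-en-1-one | CC1(C)CCC(=O)C=C1 | starting material
2 | 4,4-dimethylcyclohexa-2,5-dien-1-one | CC1(C)C=CC(=O)C=C1 | intermediate
3 | 1,1,2-tris(trimethylsilyloxy)ethene | C[Si](C)(C)OC=C(O[Si](C)(C)C)O[Si](C)(C)C | starting material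
4 | trimethylsilyl 2-[(1S)-6,6-dimethyl-3-(trimethylsilyloxy)cyclohexa-2,4-dien-1-yl]-2-(trimethylsilyloxy)acetate (carbinol epimers) | C[Si](C)(C)OC1=C[C@H](C(O[Si](C)(C)C)C(=O)O[Si](C)(C)C)C(C)(C)C=C1 | intermediate
5 | 2-hydroxy-2-[(1S)-6-(hydroxymethyl)-2,2-dimethyl-5-oxocyclohex-3-en-1-yl]acetic acid (CH2OH trans to the side chain; carbinol epimers) | OC[C@@H]1C(=O)C=CC(C)(C)[C@H]1C(O)C(=O)O | intermediate
6 | pent-1-en-3-one | CCC(=O)C=C | starting material
7 | tetrakis(trimethylsilyl) derivative of 5 (C1 silyl dienol ether, C20 and C6 silyl ethers, silyl ester) | C[Si](C)(C)OCC1=C(O[Si](C)(C)C)C=CC(C)(C)[C@H]1C(O[Si](C)(C)C)C(=O)O[Si](C)(C)C | intermediate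
8 | Michael adduct as C15 silyl enol ether (C10 quaternary; C20 and C6 silyl ethers, silyl ester) | CCC(O[Si](C)(C)C)=CC[C@]1(CO[Si](C)(C)C)C(=O)C=CC(C)(C)[C@H]1C(O[Si](C)(C)C)C(=O)O[Si](C)(C)C | intermediate
9 | seco acid: 2-hydroxy-2-[6-(hydroxymethyl)-2,2-dimethyl-5-oxo-6-(3-oxopentyl)cyclohex-3-en-1-yl]acetic acid (CH2OH cis to the side chain) | CCC(=O)CC[C@]1(CO)C(=O)C=CC(C)(C)[C@H]1C(O)C(=O)O | intermediate
10 | 7,20-lactone: ring A enone cis-fused at C5–C10 to the δ-lactone C10–C20H2–O–C7(=O)–C6H(OH)–C5; 3-oxopentyl on C10 trans to C6; C6 epimers | CCC(=O)CC[C@@]12COC(=O)C(O)[C@@H]1C(C)(C)C=CC2=O | intermediate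
11 | 7,20-hemiketal: 6,7-dihydroxy-7,20-epoxy tricycle (ring A enone, ring B as 2-oxabicyclo[2.2.2]octane), 8-propanoyl; C6 and C8 epimers | CCC(=O)C1C[C@@]23CO[C@]1(O)C(O)[C@@H]2C(C)(C)C=CC3=O | intermediate
12 | 6,7-seco aldehyde: spiro δ-lactone C10–C20H2–O–C7(=O)–C8H(propanoyl)–C9H2 on the ring A enone, C5–CHO cis to C20; C8 epimers | CCC(=O)C1C[C@]2(COC1=O)C(=O)C=CC(C)(C)[C@H]2C=O | intermediate
13 | 8-(phenylselanyl) derivative of 12 | CCC(=O)C1([Se]c3ccccc3)C[C@]2(COC1=O)C(=O)C=CC(C)(C)[C@H]2C=O | intermediate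
14 | selenoxide of 13 | CCC(=O)C1([Se](=O)c3ccccc3)C[C@]2(COC1=O)C(=O)C=CC(C)(C)[C@H]2C=O | intermediate
15 | alkylidene β-keto spirolactone (12 with C8=C9) | CCC(=O)C1=C[C@]2(COC1=O)C(=O)C=CC(C)(C)[C@H]2C=O | intermediate
16 | 1-(phenylsulfanyl)propan-2-one | CC(=O)CSc1ccccc1 | starting material
17 | 3-(phenylsulfanyl)but-3-en-2-one | CC(=O)C(=C)Sc1ccccc1 | intermediate
18 | 2-(phenylsulfanyl)-3-(trimethylsilyloxy)buta-1,3-diene | C=C(Sc1ccccc1)C(O[Si](C)(C)C)=C | intermediate
19 | Diels–Alder adduct: ring C cyclohexene (C12–SPh, C13–OSiMe3) cis-fused to the lactone at C8–C9; 8-propanoyl; 6-aldehyde | CCC(=O)[C@]12CC(O[Si](C)(C)C)=C(Sc3ccccc3)C[C@H]1[C@]1(COC2=O)C(=O)C=CC(C)(C)[C@H]1C=O | intermediate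
20 | 12-(phenylsulfanyl)-13-ketone (C12 epimers) | CCC(=O)[C@]12CC(=O)C(Sc3ccccc3)C[C@H]1[C@]1(COC2=O)C(=O)C=CC(C)(C)[C@H]1C=O | intermediate
21 | 13,15-diketone 6-aldehyde (8-propanoyl, ring C cyclohexanone) | CCC(=O)[C@]12CC(=O)CC[C@H]1[C@]1(COC2=O)C(=O)C=CC(C)(C)[C@H]1C=O | intermediate
22 | 13,15-diketone 6-alcohol | CCC(=O)[C@]12CC(=O)CC[C@H]1[C@]1(COC2=O)C(=O)C=CC(C)(C)[C@H]1CO | intermediate
23 | ring D ketol: 25 as a mixture of C16 epimers | CC1C(=O)[C@]23C[C@@]1(O)CC[C@H]2[C@]1(COC3=O)C(=O)C=CC(C)(C)[C@H]1CO | intermediate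
24 | trilithium salt of 23 (C15–C16 enolate, C13 and C6 alkoxides) | [Li+].[Li+].[Li+].CC1=C([O-])[C@]23C[C@@]1([O-])CC[C@H]2[C@]1(COC3=O)C(=O)C=CC(C)(C)[C@H]1C[O-] | intermediate
25 | (5R,8S,9S,10S,13S,16R)-6,13-dihydroxy-1,15-dioxo-6,7-secokaur-2-en-7,20-olide (kaurane atom labels) | C[C@H]1C(=O)[C@]23C[C@@]1(O)CC[C@H]2[C@]1(COC3=O)C(=O)C=CC(C)(C)[C@H]1CO | target

**Totals**
Total steps: 13. Longest linear sequence: 11 (steps 1–6 and 9–13; steps 7–8 make the diene).

**Three steps most likely to fail, with fallbacks**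

Step 2 (enantiotopic-face selection on a β-hindered dienone is unprecedented). The fallback sets out from 2 and returns at 4. Rhodium-catalysed asymmetric 1,4-addition of potassium vinyltrifluoroborate ([RhCl(C2H4)2]2, chiral diene ligand, KOH, dioxane–H2O) gives the 5-vinyl enone F1. OsO4 (cat.)/NMO dihydroxylates only the electron-rich vinyl group to the diol F2. TEMPO/NaOCl/NaClO2 oxidises the primary alcohol to the α-hydroxy acid F3. Me3SiOTf/Et3N then gives silyl dienol ether 4, which is hydroxymethylated as in step 2.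

Step 9 (the hindered C9 terminus may erode the sulfur-directed regiochemistry or the facial bias). The fallback sets out from 15 and returns at 21, bypassing steps 9 and 10. An iodine-atom-transfer radical annulation with 4-iodo-2-methoxybut-1-ene (Et3B, air, PhH, rt) is used instead. The primary radical adds to C9 anti to C5; the resulting C8 dicarbonyl radical closes 6-endo on the enol ether CH2 (C14), cis by ring constraint; iodine transfer gives the 13-iodo-13-methoxy adduct F4. Aqueous NaHCO3 hydrolyses F4 to 21.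

Step 13 (the exo-face preference of the protonation may be modest; the thermodynamic epimer is expected to be 16-epi). The fallback sets out from 23 and returns at 25. Enolate 24 (LiN(iPr)2) is trapped with PhSeBr to give the 16-phenylselanyl ketone F5. NaIO4 gives the selenoxide F6, whose syn-elimination can only take a C17 hydrogen and gives the 16-methylene enone F7. H2 with RhCl(PPh3)3 reduces only the 1,1-disubstituted alkene, from the exo face, to give 25.

**Further compounds**

F1 | step 2 | 4,4-dimethyl-5-vinylcyclohex-2-en-1-one (C5 as in 4) | C=C[C@H]1CC(=O)C=CC1(C)C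
F2 | step 2 | 5-(1,2-dihydroxyethyl)-4,4-dimethylcyclohex-2-en-1-one (carbinol epimers) | OCC(O)[C@H]1CC(=O)C=CC1(C)C
F3 | step 2 | 2-(6,6-dimethyl-3-oxocyclohex-4-en-1-yl)-2-hydroxyacetic acid (carbinol epimers) | OC(=O)C(O)[C@H]1CC(=O)C=CC1(C)C
F4 | step 9 | 13-iodo-13-methoxy annulation adduct (ring C closed; 8-propanoyl; 6-aldehyde) | CCC(=O)[C@]12CC(I)(OC)CC[C@H]1[C@]1(COC2=O)C(=O)C=CC(C)(C)[C@H]1C=O
F5 | step 13 | 16-(phenylselanyl) derivative of 23 | CC1([Se]c4ccccc4)C(=O)[C@]23C[C@@]1(O)CC[C@H]2[C@]1(COC3=O)C(=O)C=CC(C)(C)[C@H]1CO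
F6 | step 13 | selenoxide of F5 | CC1([Se](=O)c4ccccc4)C(=O)[C@]23C[C@@]1(O)CC[C@H]2[C@]1(COC3=O)C(=O)C=CC(C)(C)[C@H]1CO
F7 | step 13 | 16-methylene enone (16,17-didehydro-25) | C=C1C(=O)[C@]23C[C@@]1(O)CC[C@H]2[C@]1(COC3=O)C(=O)C=CC(C)(C)[C@H]1CO
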